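**Retrosynthetic overview**
- The strategy rests on ring A (C1'–C6', carboxyl on C1'), a 3-methylorsellinate and folded tetraketide, whose carboxyl carbon is esterified by the CH2 on C6 of phthalide ring B (C1–C7a). Ring A is therefore grown on that oxygen instead of being coupled as a hindered acid.
- Target ⇒ racemic lactol (C3 fixed last, in the crystal) ⇒ allyl 2-formylbenzoate (deallylation closes the lactol ring) ⇒ acetal/MOM-masked diaryl ester after 4'-O-methylation.
- Key disconnection: ester C–O bond plus C1'–C6' bond ⇒ diketo-dioxinone (acylketene source) + ring B benzylic alcohol; ketene capture, then aldol aromatisation.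
- Diketo-dioxinone ⇐ 2,2,6-trimethyl-4H-1,3-dioxin-4-one (γ-methylation, two C-acetylations). Ring B alcohol ⇐ 3-hydroxy-5-methoxybenzaldehyde (acetal, MOM ether, two directed ortho-metalations).
- Ring order: the benzene ring of ring B is bought, ring A is closed in step 11, the lactol ring in step 14.

Key step: step 11

Remark on the chemistry: C3 of the 3-hydroxyphthalide is a lactol carbon that epimerises in solution through the open 2-formylbenzoic acid. The route therefore carries it as the racemate and fixes the (R) configuration only in the final solid, on the assumption that the racemate crystallises as a conglomerate.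

**Route**

Step 1
Reactants: 1 2,2,6-trimethyl-4H-1,3-dioxin-4-one
Product: 3 6-ethyl-2,2-dimethyl-4H-1,3-dioxin-4-one, via lithium dienolate 2 (not isolated)
Conditions: LiN(i-Pr)2, THF, −78 °C; MeI, DMPU, −78 → −30 °C
Reagents that add atoms: iodomethane, CI
Why: Kinetic deprotonation of the C6 methyl gives the cross-conjugated dienolate 2, which methyl iodide should alkylate at the γ-carbon (vinylogous enolate alkylation of an acetoacetate γ-anion equivalent).

Step 2
Reactants: 3 6-ethyl-2,2-dimethyl-4H-1,3-dioxin-4-one
Product: 5 2,2-dimethyl-6-(3-oxobutan-2-yl)-4H-1,3-dioxin-4-one (racemic), via lithium dienolate 4 (not isolated)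
Conditions: LiN(SiMe3)2, THF, −78 °C; AcCl (0.5 equiv), −78 °C; 1 M HCl
Reagents that add atoms: acetyl chloride, CC(=O)Cl
Why: Dienolate 4 should undergo C-acylation at its γ-carbon (vinylogous Claisen acylation), the second equivalent of dienolate acting as the base that removes the acidic proton of the product and being recovered as 3.

Step 3
Reactants: 5 2,2-dimethyl-6-(3-oxobutan-2-yl)-4H-1,3-dioxin-4-one; 6 N-methoxy-N-methylacetamide
Product: 8 6-(3,5-dioxohexan-2-yl)-2,2-dimethyl-4H-1,3-dioxin-4-one (racemic, enolisable), via dilithium dianion 7 (not isolated)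
Conditions: LiN(i-Pr)2 (2.2 equiv), THF, −78 °C; 6, −78 → −20 °C; 1 M HCl to pH 3
Reagents that add atoms: none
Why: Dianion 7 should react at its last-formed, most nucleophilic terminal carbon with the Weinreb amide (Claisen-type acylation of a 1,3-dicarbonyl dianion), and the chelated tetrahedral adduct prevents over-addition.

Step 4
Reactants: 9 3-hydroxy-5-methoxybenzaldehyde
Product: 10 3-(dimethoxymethyl)-5-methoxyphenol
Conditions: HC(OMe)3, MeOH, p-TsOH (cat.), rt; then Et3N
Reagents that add atoms: trimethyl orthoformate, COC(OC)OC; methanol, CO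
Why: Acid-catalysed acetalisation, driven by the orthoformate as water scavenger, masks the aldehyde as a base-stable group that later helps to direct metalation.

Step 5
Reactants: 10 3-(dimethoxymethyl)-5-methoxyphenol
Product: 11 1-(dimethoxymethyl)-3-methoxy-5-(methoxymethoxy)benzene
Conditions: MOMCl, i-Pr2NEt, CH2Cl2, 0 °C → rt
Reagents that add atoms: chloromethyl methyl ether, COCCl
Why: O-Alkylation of the phenol under basic conditions, which the acetal tolerates, installs the MOM ether as protecting group and strong ortho-director (Williamson-type etherification).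

Step 6
Reactants: 11 1-(dimethoxymethyl)-3-methoxy-5-(methoxymethoxy)benzene
Product: 13 4-(dimethoxymethyl)-2-methoxy-6-(methoxymethoxy)benzaldehyde, via aryllithium 12 (not isolated)
Conditions: n-BuLi, THF, 0 °C; DMF, 0 °C → rt; H2O
Reagents that add atoms: N,N-dimethylformamide, CN(C)C=O
Why: Directed ortho-metalation should take place at the ring carbon flanked by the MOM ether and the methyl ether, the most acidic site through cooperative coordination, and DMF formylates the C–Li bond.

Step 7
Reactants: 13 4-(dimethoxymethyl)-2-methoxy-6-(methoxymethoxy)benzaldehyde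
Product: 14 [4-(dimethoxymethyl)-2-methoxy-6-(methoxymethoxy)phenyl]methanol
Conditions: NaBH4, MeOH, 0 °C
Reagents that add atoms: none
Why: Hydride reduction of the aldehyde by NaBH4 leaves the acetal and the MOM ether untouched.

Step 8
Reactants: 14 [4-(dimethoxymethyl)-2-methoxy-6-(methoxymethoxy)phenyl]methanol
Product: 15 {[4-(dimethoxymethyl)-2-methoxy-6-(methoxymethoxy)phenyl]methoxy}tri(propan-2-yl)silane
Conditions: i-Pr3SiCl, imidazole, DMF, rt
Reagents that add atoms: chlorotri(propan-2-yl)silane, CC(C)[Si](Cl)(C(C)C)C(C)C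
Why: Silylation of the primary alcohol removes the acidic hydroxyl before the second metalation and gives a bulky ether that fluoride later cleaves without acid.

Step 9
Reactants: 15 {[4-(dimethoxymethyl)-2-methoxy-6-(methoxymethoxy)phenyl]methoxy}tri(propan-2-yl)silane
Product: 17 prop-2-en-1-yl 6-(dimethoxymethyl)-4-methoxy-2-(methoxymethoxy)-3-{[tri(propan-2-yl)silyl]oxymethyl}benzoate, via aryllithium 16 (not isolated)
Conditions: n-BuLi, THF, −20 → 0 °C; then added to ClCO2CH2CH=CH2 (3 equiv), THF, −78 °C
Reagents that add atoms: allyl chloroformate, C=CCOC(=O)Cl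
Why: Of the two remaining ring C–H sites, the one flanked by the MOM ether and the acetal should be metalated because OMOM is a much stronger ortho-director than OMe (directed ortho-metalation), and inverse addition to excess chloroformate gives the hindered ester without double addition.

Step 10
Reactants: 17 prop-2-en-1-yl 6-(dimethoxymethyl)-4-methoxy-2-(methoxymethoxy)-3-{[tri(propan-2-yl)silyl]oxymethyl}benzoate
Product: 18 prop-2-en-1-yl 6-(dimethoxymethyl)-3-(hydroxymethyl)-4-methoxy-2-(methoxymethoxy)benzoate
Conditions: Bu4NF, THF, 0 °C → rt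
Reagents that add atoms: none
Why: Fluoride cleaves the Si–O bond (desilylation) under non-acidic conditions that spare the acetal, the MOM ether and the hindered allyl ester, and the freed hydroxyl is meta to the ester and cannot lactonise.

Step 11
Reactants: 8 6-(3,5-dioxohexan-2-yl)-2,2-dimethyl-4H-1,3-dioxin-4-one; 18 prop-2-en-1-yl 6-(dimethoxymethyl)-3-(hydroxymethyl)-4-methoxy-2-(methoxymethoxy)benzoate
Product: 22 prop-2-en-1-yl 6-(dimethoxymethyl)-3-[(2,4-dihydroxy-3,6-dimethylbenzoyl)oxymethyl]-4-methoxy-2-(methoxymethoxy)benzoate, via acylketene 19 (not isolated), via triketo ester 20 (not isolated), via aldol adduct 21 (not isolated)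
Conditions: 8 (1.5 equiv), PhMe (0.2 M in 18), 110 °C; then Cs2CO3, MeOH, rt; then AcOH
Reagents that add atoms: none
Why: Heating extrudes acetone from 8 in a retro-[4+2] reaction and gives acylketene 19, which is captured by the primary benzylic hydroxyl of 18, the only protic nucleophile in either partner, to form the ester C–O bond of triketo ester 20 (chain C1 ester carbonyl to C8 methyl, methyl branch on C4). Cs2CO3 then forms the C2–C3 enolate, whose C2 adds to the C7 ketone in a 6-(enolendo)-exo-trig aldol closure that makes the C1'–C6' bond of ring A, and loss of water from adduct 21 with enolisation of the C3 and C5 carbonyls should deliver the aromatic resorcylate 22. The closest known reaction type is the thermolysis of diketo-dioxinones in the presence of alcohols followed by base-mediated aldol aromatisation to resorcylate esters, here applied to a chain with a C-methyl branch and to a hindered alcohol. No stereocentre is set, because the racemic methyl-bearing carbon of 8 and the carbinol carbon of 21 both end as sp2 ring atoms. The step needs aldol closure of C2 onto C7 to win over Claisen closure onto the ester, oxygen cyclisation to pyranones and capture of the ketene by its own enol; the poorly electrophilic ester, the mild base at room temperature and a concentrated solution of 18 favour it, and the MOM ether and allyl ester keep the ring B phenol and acid away from the ketene. The ester is thus made under neutral conditions, without activation of a di-ortho-substituted salicylic acid in the presence of the acetal and the acid-sensitive benzylic position.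

Step 12
Reactants: 22 prop-2-en-1-yl 6-(dimethoxymethyl)-3-[(2,4-dihydroxy-3,6-dimethylbenzoyl)oxymethyl]-4-methoxy-2-(methoxymethoxy)benzoate
Product: 23 prop-2-en-1-yl 6-(dimethoxymethyl)-3-[(2-hydroxy-4-methoxy-3,6-dimethylbenzoyl)oxymethyl]-4-methoxy-2-(methoxymethoxy)benzoate
Conditions: MeI (1.2 equiv), K2CO3 (1.1 equiv), acetone, rt
Reagents that add atoms: iodomethane, CI
Why: O-Methylation (Williamson ether synthesis) should take the more acidic, non-chelated 4'-hydroxyl while the 2'-hydroxyl stays hydrogen-bonded to the ester carbonyl, and ring B has no free phenol that could expel the benzylic carboxylate under base.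

Step 13
Reactants: 23 prop-2-en-1-yl 6-(dimethoxymethyl)-3-[(2-hydroxy-4-methoxy-3,6-dimethylbenzoyl)oxymethyl]-4-methoxy-2-(methoxymethoxy)benzoate
Product: 24 prop-2-en-1-yl 6-formyl-2-hydroxy-3-[(2-hydroxy-4-methoxy-3,6-dimethylbenzoyl)oxymethyl]-4-methoxybenzoate
Conditions: 2 M aq. HCl/THF (1:2), rt → 40 °C
Reagents that add atoms: water, O
Why: Acid hydrolysis should open the dimethyl acetal first and then the aryl MOM ether, and the benzylic ester should survive because the para-formyl and meta-ester groups of ring B disfavour benzylic ionisation once the aldehyde is free.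

Step 14
Reactants: 24 prop-2-en-1-yl 6-formyl-2-hydroxy-3-[(2-hydroxy-4-methoxy-3,6-dimethylbenzoyl)oxymethyl]-4-methoxybenzoate
Product: 26 [(3RS)-3,7-dihydroxy-5-methoxy-1-oxo-1,3-dihydro-2-benzofuran-6-yl]methyl 2-hydroxy-4-methoxy-3,6-dimethylbenzoate (racemate), via open-chain acid 25 (not isolated)
Conditions: Pd(PPh3)4 (5 mol %), 4-MeC6H4SO2Na, THF/H2O, rt; then 0.1 M HCl to pH 3, 0 °C
Reagents that add atoms: none
Why: Zerovalent palladium ionises the allyl ester to a π-allyl complex that the sulfinate traps (Tsuji–Trost deallylation, with a scavenger that is neither an amine nor a hydride because of the aldehyde), and the freed 2-formylbenzoic acid 25 should close spontaneously to the lactol (5-exo-trig, ring–chain tautomerism) as the racemate.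

Step 15
Reactants: 26 [(3RS)-3,7-dihydroxy-5-methoxy-1-oxo-1,3-dihydro-2-benzofuran-6-yl]methyl 2-hydroxy-4-methoxy-3,6-dimethylbenzoate (racemate)
Product: 27 [(3R)-3,7-dihydroxy-5-methoxy-1-oxo-1,3-dihydro-2-benzofuran-6-yl]methyl 2-hydroxy-4-methoxy-3,6-dimethylbenzoate
Conditions: slurry in EtOAc/heptane, AcOH (5 mol %), glass beads, 25 °C, seeded with (R) crystals of 27 from a milligram-scale separation on a chiral stationary phase
Reagents that add atoms: none
Why: Proposed new method: in solution the two enantiomers interconvert through opening of the lactol to the achiral acid 25, while in a ground slurry the small crystals dissolve and the seeded hand grows, so the whole solid should be funnelled into the (R) form and the handedness of the seed sets C3; the closest known reaction type is attrition-enhanced deracemisation (Viedma ripening) of conglomerate-forming compounds that racemise in solution, which has not been shown for 3-hydroxyphthalides.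

**Compound list**

1 | 2,2,6-trimethyl-4H-1,3-dioxin-4-one | CC1=CC(=O)OC(C)(C)O1 | starting material
2 | lithium 2,2-dimethyl-6-methylidene-6H-1,3-dioxin-4-olate (dienolate of 1) | [Li+].[O-]C1=CC(=C)OC(C)(C)O1 | intermediate (not isolated)
3 | 6-ethyl-2,2-dimethyl-4H-1,3-dioxin-4-one | CCC1=CC(=O)OC(C)(C)O1 | intermediate
4 | lithium 6-ethylidene-2,2-dimethyl-6H-1,3-dioxin-4-olate (dienolate of 3) | [Li+].[O-]C1=CC(=CC)OC(C)(C)O1 | intermediate (not isolated)
5 | 2,2-dimethyl-6-(3-oxobutan-2-yl)-4H-1,3-dioxin-4-one (racemic) | CC(=O)C(C)C1=CC(=O)OC(C)(C)O1 | intermediate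
6 | N-methoxy-N-methylacetamide | CC(=O)N(C)OC | starting material
7 | dilithium 2,2-dimethyl-6-(3-oxidobut-3-en-2-ylidene)-6H-1,3-dioxin-4-olate (dianion of 5) | [Li+].[Li+].C=C([O-])C(C)=C1C=C([O-])OC(C)(C)O1 | intermediate (not isolated)
8 | 6-(3,5-dioxohexan-2-yl)-2,2-dimethyl-4H-1,3-dioxin-4-one (racemic, enolisable) | CC(=O)CC(=O)C(C)C1=CC(=O)OC(C)(C)O1 | intermediate
9 | 3-hydroxy-5-methoxybenzaldehyde | COc1cc(O)cc(C=O)c1 | starting material
10 | 3-(dimethoxymethyl)-5-methoxyphenol | COc1cc(O)cc(C(OC)OC)c1 | intermediate
11 | 1-(dimethoxymethyl)-3-methoxy-5-(methoxymethoxy)benzene | COCOc1cc(OC)cc(C(OC)OC)c1 | intermediate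
12 | [4-(dimethoxymethyl)-2-methoxy-6-(methoxymethoxy)phenyl]lithium | [Li]c1c(OC)cc(C(OC)OC)cc1OCOC | intermediate (not isolated)
13 | 4-(dimethoxymethyl)-2-methoxy-6-(methoxymethoxy)benzaldehyde | O=Cc1c(OC)cc(C(OC)OC)cc1OCOC | intermediate
14 | [4-(dimethoxymethyl)-2-methoxy-6-(methoxymethoxy)phenyl]methanol | OCc1c(OC)cc(C(OC)OC)cc1OCOC | intermediate
15 | {[4-(dimethoxymethyl)-2-methoxy-6-(methoxymethoxy)phenyl]methoxy}tri(propan-2-yl)silane | CC(C)[Si](OCc1c(OC)cc(C(OC)OC)cc1OCOC)(C(C)C)C(C)C | intermediate
16 | [2-(dimethoxymethyl)-4-methoxy-6-(methoxymethoxy)-5-{[tri(propan-2-yl)silyl]oxymethyl}phenyl]lithium | [Li]c1c(C(OC)OC)cc(OC)c(CO[Si](C(C)C)(C(C)C)C(C)C)c1OCOC | intermediate (not isolated)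
17 | prop-2-en-1-yl 6-(dimethoxymethyl)-4-methoxy-2-(methoxymethoxy)-3-{[tri(propan-2-yl)silyl]oxymethyl}benzoate | C=CCOC(=O)c1c(C(OC)OC)cc(OC)c(CO[Si](C(C)C)(C(C)C)C(C)C)c1OCOC | intermediate
18 | prop-2-en-1-yl 6-(dimethoxymethyl)-3-(hydroxymethyl)-4-methoxy-2-(methoxymethoxy)benzoate | C=CCOC(=O)c1c(C(OC)OC)cc(OC)c(CO)c1OCOC | intermediate
19 | 4-methyloct-1-ene-1,3,5,7-tetrone (acylketene) | CC(=O)CC(=O)C(C)C(=O)C=C=O | intermediate (not isolated)
20 | prop-2-en-1-yl 6-(dimethoxymethyl)-4-methoxy-2-(methoxymethoxy)-3-[(4-methyl-3,5,7-trioxooctanoyl)oxymethyl]benzoate (triketo ester, racemic, enolisable) | CC(=O)CC(=O)C(C)C(=O)CC(=O)OCc1c(OC)cc(C(OC)OC)c(C(=O)OCC=C)c1OCOC | intermediate (not isolated)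
21 | prop-2-en-1-yl 6-(dimethoxymethyl)-3-[(2-hydroxy-2,5-dimethyl-4,6-dioxocyclohexane-1-carbonyl)oxymethyl]-4-methoxy-2-(methoxymethoxy)benzoate (aldol adduct, mixture of stereoisomers and enol forms) | CC1(O)CC(=O)C(C)C(=O)C1C(=O)OCc1c(OC)cc(C(OC)OC)c(C(=O)OCC=C)c1OCOC | intermediate (not isolated)
22 | prop-2-en-1-yl 6-(dimethoxymethyl)-3-[(2,4-dihydroxy-3,6-dimethylbenzoyl)oxymethyl]-4-methoxy-2-(methoxymethoxy)benzoate | Cc1cc(O)c(C)c(O)c1C(=O)OCc1c(OC)cc(C(OC)OC)c(C(=O)OCC=C)c1OCOC | intermediate
23 | prop-2-en-1-yl 6-(dimethoxymethyl)-3-[(2-hydroxy-4-methoxy-3,6-dimethylbenzoyl)oxymethyl]-4-methoxy-2-(methoxymethoxy)benzoate | COc1cc(C)c(C(=O)OCc2c(OC)cc(C(OC)OC)c(C(=O)OCC=C)c2OCOC)c(O)c1C | intermediate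
24 | prop-2-en-1-yl 6-formyl-2-hydroxy-3-[(2-hydroxy-4-methoxy-3,6-dimethylbenzoyl)oxymethyl]-4-methoxybenzoate | COc1cc(C)c(C(=O)OCc2c(OC)cc(C=O)c(C(=O)OCC=C)c2O)c(O)c1C | intermediate
25 | 6-formyl-2-hydroxy-3-[(2-hydroxy-4-methoxy-3,6-dimethylbenzoyl)oxymethyl]-4-methoxybenzoic acid | COc1cc(C)c(C(=O)OCc2c(OC)cc(C=O)c(C(=O)O)c2O)c(O)c1C | intermediate (not isolated)
26 | [(3RS)-3,7-dihydroxy-5-methoxy-1-oxo-1,3-dihydro-2-benzofuran-6-yl]methyl 2-hydroxy-4-methoxy-3,6-dimethylbenzoate (racemate) | COc1cc(C)c(C(=O)OCc2c(OC)cc3c(c2O)C(=O)OC3O)c(O)c1C | intermediate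
27 | [(3R)-3,7-dihydroxy-5-methoxy-1-oxo-1,3-dihydro-2-benzofuran-6-yl]methyl 2-hydroxy-4-methoxy-3,6-dimethylbenzoate | COc1cc(C)c(C(=O)OCc2c(OC)cc3c(c2O)C(=O)O[C@H]3O)c(O)c1C | target

**Step count and risks**

Total step count: 15 (steps 1–3 dioxinone branch, steps 4–10 ring B branch, steps 11–15 after convergence).
Longest linear sequence: 12 steps (steps 4–15, from 9).

Steps most likely to fail:

1. Step 15. The racemate may crystallise as a racemic compound instead of a conglomerate, or the enantiomers may interconvert too slowly in the slurry, so that grinding with seeds gives no enrichment. The fallback uses known chemistry and sets out from 26. The racemate is resolved by preparative chromatography on silica-bound amylose tris(3,5-dimethylphenylcarbamate) with heptane/EtOAc at 5 °C, and the (R) fractions are evaporated cold to give 27. The unwanted (S)-enantiomer F1 is left in EtOAc with a trace of AcOH until it has re-equilibrated to 26 and is injected again. The fallback comes back to the route at 27.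

2. Step 11. The acylketene may cyclise onto its own enol oxygen before the hindered alcohol captures it, or the triketo ester may close through oxygen or by Claisen condensation faster than by the aldol path. The fallback sets out from 18 and forms ring A beforehand. Purchased methyl 2,4-dihydroxy-3,6-dimethylbenzoate F2 is methylated at the non-chelated 4-hydroxyl (MeI, K2CO3, acetone, rt) to methyl 2-hydroxy-4-methoxy-3,6-dimethylbenzoate F3. This is saponified (KOH, aqueous DMSO, 80 °C; then cold dilute HCl) to 2-hydroxy-4-methoxy-3,6-dimethylbenzoic acid F4. F4 and 18 are joined by a Mitsunobu esterification (PPh3, diisopropyl azodicarboxylate, THF, 0 °C), in which the carboxylate attacks the activated benzylic carbon, so the hindered acid is never used as an acyl electrophile. This gives 23 directly, and the route is rejoined at 23 before step 13.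

3. Step 9. Deprotonation at the benzylic CH2OSi carbon, followed by migration of silicon from oxygen to carbon, may compete with ring metalation. Selectivity between the two ring sites rests on OMOM outranking OMe as director. The fallback sets out from 13 and carries the benzylic carbon as an aldehyde masked in the flask. Lithium 4-methylpiperazin-1-ide (from 1-methylpiperazine and n-BuLi, THF, −20 °C) adds to the aldehyde to give the lithium α-amino alkoxide F5, which has no acidic benzylic hydrogen and no silyl group. n-BuLi then metalates the ring between the MOM ether and the acetal to give the ring-lithiated α-amino alkoxide F6. Addition to allyl chloroformate at −78 °C and aqueous work-up release prop-2-en-1-yl 6-(dimethoxymethyl)-3-formyl-4-methoxy-2-(methoxymethoxy)benzoate F7. NaBH4 in MeOH at −20 °C reduces only the aldehyde and gives 18, where the route is rejoined; steps 7, 8 and 10 are then not needed.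

**Further compounds**

F1 | step 15 | [(3S)-3,7-dihydroxy-5-methoxy-1-oxo-1,3-dihydro-2-benzofuran-6-yl]methyl 2-hydroxy-4-methoxy-3,6-dimethylbenzoate | COc1cc(C)c(C(=O)OCc2c(OC)cc3c(c2O)C(=O)O[C@@H]3O)c(O)c1C
F2 | step 11 | methyl 2,4-dihydroxy-3,6-dimethylbenzoate (purchased) | COC(=O)c1c(C)cc(O)c(C)c1O
F3 | step 11 | methyl 2-hydroxy-4-methoxy-3,6-dimethylbenzoate | COC(=O)c1c(C)cc(OC)c(C)c1O
F4 | step 11 | 2-hydroxy-4-methoxy-3,6-dimethylbenzoic acid | OC(=O)c1c(C)cc(OC)c(C)c1O
F5 | step 9 | lithium [4-(dimethoxymethyl)-2-methoxy-6-(methoxymethoxy)phenyl](4-methylpiperazin-1-yl)methanolate | [Li+].[O-]C(N1CCN(C)CC1)c1c(OC)cc(C(OC)OC)cc1OCOC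
F6 | step 9 | lithium [4-(dimethoxymethyl)-5-lithio-2-methoxy-6-(methoxymethoxy)phenyl](4-methylpiperazin-1-yl)methanolate | [Li+].[O-]C(N1CCN(C)CC1)c1c(OC)cc(C(OC)OC)c([Li])c1OCOC
F7 | step 9 | prop-2-en-1-yl 6-(dimethoxymethyl)-3-formyl-4-methoxy-2-(methoxymethoxy)benzoate | C=CCOC(=O)c1c(C(OC)OC)cc(OC)c(C=O)c1OCOC
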